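The retrosynthesis (labdane numbering) first cuts the O6–acetyl bond and C8=C17. It then removes the (Z)-diene chain at C13–C14 and C9–C11, and traces the C10 methyl back to a cyclopropane (C9–C20 re-joined). The cyclopropane goes back to the C9=C10 alkene of an 8β-allylic alcohol, ring B is cut at C9=C10 and C5–C6, and C4–C18 is cut last.
The key step is possible because, in ring B, the chain C8–C9–C10 links the future methylene carbon C8 to the quaternary A/B fusion carbon C10 through a single CH. A CH2 laid over C9=C10 therefore becomes a cyclopropyl ketone once C8 is a ketone. Its reductive opening leaves C20 as the C10 methyl group and leaves the enolate only between C8 and C9.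
In the forward direction, ring A is bought as a cyclohexenone ester and ring B is closed by metathesis at the alcohol oxidation level. The three-membered ring is then added and opened, the chain is joined at C9 by enolate alkylation and completed by vinylation, and C8 methylenation and silyl-to-acetyl exchange finish the route.
C4 comes from a chiral copper catalyst and C8 (temporary) from (R)-2-vinyloxirane. C6 and C5 come from an aldehyde-controlled aldol, C10 from hydroxyl direction, and C9 from equilibration to the equatorial chain. The 12Z geometry comes from directed hydroalumination–iodination and a stereoretentive coupling.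

Key step: step 12

Remark: labdane numbering is used for all intermediates (ring A = C1–C5 and C10, ring B = C5–C10, C18 = 4α-methyl, C19 = ester carbon, C20 = angular methyl, α = face of H5, β = face of C20), and (R)-2-vinyloxirane is assumed to be a catalogue compound (otherwise one hydrolytic kinetic resolution of butadiene monoxide is added).

Step 1
Reactants: 1 1,3-dithiane; 2 (R)-2-vinyloxirane
Product: 4 (S)-1-(1,3-dithian-2-yl)but-3-en-2-ol, via 2-lithio-1,3-dithiane 3 (not isolated)
Conditions: n-BuLi, THF, −20 °C; then 2, −78 → 0 °C; H2O quench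
Reagents that add atoms: none
Why: Corey–Seebach umpolung in which the unhindered lithiodithiane opens the vinyl epoxide by SN2 attack at its terminal CH2, so the C8–O stereocentre of 2 is carried over untouched.

Step 2
Reactants: 4 (S)-1-(1,3-dithian-2-yl)but-3-en-2-ol
Product: 5 (S)-2-[2-(4-methoxybenzyloxy)but-3-enyl]-1,3-dithiane
Conditions: NaH, 4-methoxybenzyl chloride, Bu4NI (cat.), DMF, 0 °C → rt
Reagents that add atoms: 4-methoxybenzyl chloride COc1ccc(CCl)cc1
Why: Williamson etherification of the sodium alkoxide, the PMB group being chosen because β-OPMB aldehydes give the strongest 1,3-induction in step 7 and because it can later be removed next to a TBS ether.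

Step 3
Reactants: 5 (S)-2-[2-(4-methoxybenzyloxy)but-3-enyl]-1,3-dithiane
Product: 6 (S)-3-(4-methoxybenzyloxy)pent-4-enal
Conditions: MeI, CaCO3, MeCN–H2O (9:1), 40 °C
Reagents that add atoms: water O
Why: S-methylation turns the dithiane into a leaving group and carbonate-buffered hydrolysis frees the aldehyde under near-neutral conditions that avoid β-elimination of the allylic ether.

Step 4
Reactants: 7 but-2-yn-1-ol
Product: 9 (Z)-3-iodobut-2-en-1-ol, via cyclic sodium alkenylalanate 8 (not isolated)
Conditions: NaAlH2(OCH2CH2OMe)2, THF, 0 °C → rt; I2, −78 °C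
Reagents that add atoms: iodine II
Why: Hydroxyl-directed trans-hydroalumination of a propargylic alcohol puts aluminium on the distal alkyne carbon inside the five-membered alanate 8, and iodinolysis with retention therefore gives only the Z-iodoalkene that later becomes the 12Z double bond.

Step 5
Reactants: 9 (Z)-3-iodobut-2-en-1-ol
Product: 10 (Z)-1-bromo-3-iodobut-2-ene
Conditions: CBr4, PPh3, CH2Cl2, 0 °C
Reagents that add atoms: carbon tetrabromide BrC(Br)(Br)Br
Why: Appel bromination converts the primary allylic alcohol under neutral conditions by SN2 displacement of the oxyphosphonium ion without touching the alkenyl iodide or its geometry.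

Step 6
Reactants: 11 methyl 3-oxocyclohex-1-ene-1-carboxylate; 12 dimethylzinc
Product: 14 methyl (S)-1-methyl-3-(trimethylsilyloxy)cyclohex-2-ene-1-carboxylate, via methylzinc enolate 13 (not isolated)
Conditions: 12 (3 equiv), (CuOTf)2·C6H6 (2.5 mol %), chiral bidentate N-heterocyclic carbene ligand (5 mol %), Et2O, −30 °C; then TMSOTf, −78 → 0 °C
Reagents that add atoms: dimethylzinc C[Zn]C; trimethylsilyl triflate C[Si](C)(C)OS(=O)(=O)C(F)(F)F
Why: Copper-catalysed enantioselective conjugate addition of a dialkylzinc to a cyclic unsaturated γ-keto ester, a known way to all-carbon quaternary centres, in which methyl adds β to the ketone at the ester-bearing carbon, the chiral carbene ligand (antipode chosen for 4S) selects the alkene face, and TMSOTf fixes enolate 13 regiospecifically as the C5=C10 silyl enol ether.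

Step 7
Reactants: 14 methyl (S)-1-methyl-3-(trimethylsilyloxy)cyclohex-2-ene-1-carboxylate; 6 (S)-3-(4-methoxybenzyloxy)pent-4-enal
Product: 15 methyl (1S,2R)-2-[(1S,3S)-1-hydroxy-3-(4-methoxybenzyloxy)pent-4-enyl]-1-methyl-3-oxocyclohexane-1-carboxylate
Conditions: BF3·OEt2, CH2Cl2, −78 °C; cold aq NaHCO3 quench
Reagents that add atoms: none
Why: Mukaiyama aldol through an open antiperiplanar transition state in which BF3-bound 6 is attacked on the face set by the polar 1,3-anti induction model (6S, anti to the C8 ether), its chain turns away from quaternary C4 so that the syn C5/C6 relationship results, and, because CH3 and CO2Me at C4 differ little in size, the aldehyde decides which enol ether face reacts, namely the one anti to the pseudo-axial methyl group (5R, chain cis to the ester).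

Step 8
Reactants: 15 aldol adduct
Product: 16 6-O-TBS ether of 15 (C10 ketone; 8-OPMB)
Conditions: TBSOTf, 2,6-lutidine, CH2Cl2, −78 → 0 °C (on the crude aldol)
Reagents that add atoms: tert-butyldimethylsilyl triflate CC(C)(C)[Si](C)(C)OS(=O)(=O)C(F)(F)F
Why: Silylation with the triflate is fast even for a hindered carbinol at low temperature and is run at once so that the C6 hydroxyl can neither lactonise onto the cis C19 ester nor undergo retro-aldol cleavage.

Step 9
Reactants: 16 silyloxy ketone; 17 dimethyltitanocene
Product: 18 C10 exocyclic methylene compound (6-OTBS; 8-OPMB)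
Conditions: 17 (2 equiv), toluene, 70 °C, dark
Reagents that add atoms: dimethyltitanocene C[Ti+2]C.c1cc[cH-]c1.c1cc[cH-]c1
Why: Petasis methylenation, in which thermally generated Cp2Ti=CH2 is non-basic so that the β-silyloxy ketone is neither epimerised at C5 nor eliminated, and in which a ketone reacts ahead of the tertiary, neopentyl-type ester.

Step 10
Reactants: 18 PMB ether
Product: 19 methyl (1S,2R)-2-[(1S,3S)-1-(tert-butyldimethylsilyloxy)-3-hydroxypent-4-enyl]-1-methyl-3-methylenecyclohexane-1-carboxylate
Conditions: DDQ, CH2Cl2–pH 7 buffer (10:1), 0 °C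
Reagents that add atoms: none
Why: Oxidative cleavage of the electron-rich benzyl ether by DDQ (hydride abstraction, then hydrolysis of the oxocarbenium ion) leaves the silyl ether, the ester and the unactivated alkenes alone.

Step 11
Reactants: 19 dienol
Product: 20 methyl (1S,6S,8S,8aR)-8-(tert-butyldimethylsilyloxy)-6-hydroxy-1-methyl-1,2,3,4,6,7,8,8a-octahydronaphthalene-1-carboxylate (8β-allylic alcohol; C9=C10; 6α-OTBS; 5α-H)
Conditions: second-generation Hoveyda–Grubbs catalyst (5 mol %), 1,4-benzoquinone (10 mol %), toluene, 80 °C
Reagents that add atoms: none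
Why: Ring-closing metathesis in which the catalyst loads on the monosubstituted vinyl carbinol and closes ring B onto the 1,1-disubstituted alkene with loss of ethene, giving the allylic alcohol directly with C8 already set and bypassing the 6-silyloxy enone, which would be one β-elimination away from a phenol.

Step 12
Reactants: 20 bicyclic 8β-allylic alcohol; 21 diiodomethane
Product: 23 cyclopropyl carbinol (CH2 = C20 bridging C9 and C10 on the β face; 8β-OH; 6α-OTBS; 5α-H), via iodomethylzinc alkoxide 22 (not isolated)
Conditions: Et2Zn (5 equiv), 21 (10 equiv), CH2Cl2, −20 °C → rt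
Reagents that add atoms: diiodomethane ICI
Why: Et2Zn deprotonates the 8β-hydroxyl and exchange with CH2I2 gives the iodomethylzinc alkoxide 22, which (alone or aggregated with further zinc carbenoid) hands its CH2 to the neighbouring C9=C10 bond through the concerted butterfly transition state of the Furukawa-modified Simmons–Smith reaction. The closest known reaction type is the hydroxyl-directed cyclopropanation of cyclohex-2-enols, including trisubstituted ring-fusion alkenes used as masked angular methyl groups. The three-membered ring (C9, C10, C20) closes in one suprafacial [2+1] methylene transfer in which C9–C20 and C10–C20 form together, so that no rotation or cationic intermediate can intervene. C10 and C9 are both fixed by the 8β-oxygen, because zinc is anchored on the β face and can release CH2 only there, which places C20 β and trans to the 5α-hydrogen. The step needs face selectivity in favour of a β face that also carries the pseudo-axial C19 ester, and this is secured by the large rate acceleration through the zinc alkoxide, by possible extra coordination of the ester carbonyl on the same face, and by the inability of the 6α-silyl ether to bind zinc. Chemoselectivity is no issue because C9=C10 is the only alkene in 20.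

Step 13
Reactants: 23 cyclopropyl carbinol
Product: 24 cyclopropyl ketone (C8=O; C20 bridging C9 and C10 on the β face)
Conditions: Dess–Martin periodinane, CH2Cl2, rt
Reagents that add atoms: none
Why: Dess–Martin oxidation converts the secondary carbinol under mild conditions without opening the cyclopropane or disturbing the silyl ether and ester.

Step 14
Reactants: 24 cyclopropyl ketone
Product: 26 C8–C9 trimethylsilyl enol ether carrying the 10β-methyl group (6α-OTBS), via samarium enolate 25 (not isolated)
Conditions: SmI2 (2.5 equiv), HMPA (10 equiv), t-BuOH (1.0 equiv), THF, −78 °C; then TMSCl (5 equiv), −78 → 0 °C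
Reagents that add atoms: trimethylsilyl chloride C[Si](C)(C)Cl
Why: Single-electron reduction gives the C8 ketyl, which breaks the exocyclic C9–C20 bond (the cyclopropane bond best aligned with the carbonyl π system, C9–C10 lying near its nodal plane), the primary C20 radical is reduced further and protonated by tert-butanol to the angular methyl group, and the surviving trivalent samarium enolate is O-silylated, a known ring opening–enolate trapping sequence of cyclopropyl ketones that leaves the ester untouched.

Step 15
Reactants: 26 silyl enol ether; 10 (Z)-1-bromo-3-iodobut-2-ene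
Product: 28 9α-[(Z)-3-iodobut-2-enyl] 8-ketone (9-epi series; 9β-H), via lithium enolate 27 (not isolated)
Conditions: MeLi (1.05 equiv), THF, 0 °C; DMPU, then 10, −78 → −20 °C
Reagents that add atoms: none
Why: Regiospecific lithium enolate generation from a silyl enol ether followed by SN2 alkylation with a reactive allylic bromide, in which carbon attack occurs axially on the α face anti to the C20 methyl group and the hindered C19 ester and the alkenyl iodide are left alone.

Step 16
Reactants: 28 9α-alkyl ketone
Product: 29 9β-[(Z)-3-iodobut-2-enyl] 8-ketone (9α-H; natural C9 configuration)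
Conditions: NaOMe (0.2 equiv), MeOH, 0 °C → rt
Reagents that add atoms: none
Why: Base-mediated equilibration through the enolate moves the chain from the axial 9α position, where it faces three syn-axial hydrogens, to the equatorial 9β position, while the equatorial 6α-silyloxy group lies close to the nodal plane of a C7–C8 enolate and is therefore poorly set up for E1cB loss.

Step 17
Reactants: 29 alkenyl iodide; 30 tributyl(vinyl)stannane
Product: 31 (12Z)-dienyl 8-ketone (6α-OTBS)
Conditions: 30 (1.5 equiv), Pd2(dba)3 (5 mol %), AsPh3 (20 mol %), NMP, rt → 40 °C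
Reagents that add atoms: tributyl(vinyl)stannane C=C[Sn](CCCC)(CCCC)CCCC
Why: Stille coupling proceeds with retention of the alkene geometry under neutral conditions and is placed at the ketone stage so that the alkenylpalladium intermediate finds no C8=C17 alkene for an intramolecular Heck reaction.

Step 18
Reactants: 31 dienyl ketone; 17 dimethyltitanocene
Product: 32 methyl 6α-(tert-butyldimethylsilyloxy)labda-8(17),12Z,14-trien-19-oate
Conditions: 17 (3 equiv), toluene, 75 °C, dark
Reagents that add atoms: dimethyltitanocene C[Ti+2]C.c1cc[cH-]c1.c1cc[cH-]c1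
Why: Petasis methylenation of the hindered C8 ketone is non-basic, so that C9 is not epimerised and the β-silyloxy group is not eliminated, and the temperature is far below that needed for a sigmatropic hydrogen shift in the Z-diene.

Step 19
Reactants: 32 silyl ether
Product: 33 methyl 6α-hydroxylabda-8(17),12Z,14-trien-19-oate
Conditions: Bu4NF, THF, rt → 50 °C
Reagents that add atoms: none
Why: Fluoride-induced desilylation spares the alkenes and the hindered ester, and in the trans-decalin the equatorial 6α-hydroxyl cannot reach the axial C19 ester, so no lactone forms.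

Step 20
Reactants: 33 6α-alcohol
Product: 34 methyl 6α-acetoxylabda-8(17),12Z,14-trien-19-oate (CNP0212193.2)
Conditions: Ac2O, DMAP (cat.), pyridine, rt
Reagents that add atoms: acetic anhydride CC(=O)OC(C)=O
Why: DMAP-catalysed acylation esterifies the hindered equatorial secondary alcohol with retention at C6 and affects no other group.

Compound list
1 | 1,3-dithiane | C1CSCSC1 | starting material
2 | (R)-2-vinyloxirane | C=C[C@@H]1CO1 | starting material
3 | 2-lithio-1,3-dithiane | [Li]C1SCCCS1 | intermediate
4 | (S)-1-(1,3-dithian-2-yl)but-3-en-2-ol | C=C[C@@H](O)CC1SCCCS1 | intermediate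
5 | (S)-2-[2-(4-methoxybenzyloxy)but-3-enyl]-1,3-dithiane | C=C[C@@H](OCc1ccc(OC)cc1)CC2SCCCS2 | intermediate
6 | (S)-3-(4-methoxybenzyloxy)pent-4-enal | C=C[C@@H](OCc1ccc(OC)cc1)CC=O | intermediate
7 | but-2-yn-1-ol | CC#CCO | starting material
8 | cyclic sodium alkenylalanate from 7 | CC1=CCO[Al-]1(OCCOC)OCCOC.[Na+] | intermediate
9 | (Z)-3-iodobut-2-en-1-ol | C/C(I)=C/CO | intermediate
10 | (Z)-1-bromo-3-iodobut-2-ene | C/C(I)=C/CBr | intermediate
11 | methyl 3-oxocyclohex-1-ene-1-carboxylate | COC(=O)C1=CC(=O)CCC1 | starting material
12 | dimethylzinc | C[Zn]C | starting material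
13 | methylzinc enolate (C5=C10, 4S) | C1=C(O[Zn]C)CCC[C@]1(C)C(=O)OC | intermediate
14 | methyl (S)-1-methyl-3-(trimethylsilyloxy)cyclohex-2-ene-1-carboxylate | C1=C(O[Si](C)(C)C)CCC[C@]1(C)C(=O)OC | intermediate
15 | aldol adduct, methyl (1S,2R)-2-[(1S,3S)-1-hydroxy-3-(4-methoxybenzyloxy)pent-4-enyl]-1-methyl-3-oxocyclohexane-1-carboxylate | C=C[C@@H](OCc1ccc(OC)cc1)C[C@H](O)[C@@H]2C(=O)CCC[C@]2(C)C(=O)OC | intermediate
16 | 6-O-TBS ether of 15 | C=C[C@@H](OCc1ccc(OC)cc1)C[C@H](O[Si](C)(C)C(C)(C)C)[C@@H]2C(=O)CCC[C@]2(C)C(=O)OC | intermediate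
17 | dimethyltitanocene, Cp2TiMe2 | C[Ti+2]C.c1cc[cH-]c1.c1cc[cH-]c1 | starting material
18 | C10 exocyclic methylene compound (6-OTBS, 8-OPMB) | C=C[C@@H](OCc1ccc(OC)cc1)C[C@H](O[Si](C)(C)C(C)(C)C)[C@@H]2C(=C)CCC[C@]2(C)C(=O)OC | intermediate
19 | dienol (6-OTBS, free 8-OH) | C=C[C@@H](O)C[C@H](O[Si](C)(C)C(C)(C)C)[C@@H]1C(=C)CCC[C@]1(C)C(=O)OC | intermediate
20 | bicyclic 8β-allylic alcohol (C9=C10, 6α-OTBS, 5α-H, 4β-CO2Me) | O[C@H]1C[C@H](O[Si](C)(C)C(C)(C)C)[C@@H]2C(=C1)CCC[C@]2(C)C(=O)OC | intermediate
21 | diiodomethane | ICI | starting material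
22 | iodomethylzinc alkoxide of 20 | IC[Zn]O[C@H]1C[C@H](O[Si](C)(C)C(C)(C)C)[C@@H]2C(=C1)CCC[C@]2(C)C(=O)OC | intermediate
23 | cyclopropyl carbinol (C20 bridging C9 and C10 on the β face, 8β-OH) | C3[C@H]1[C@@H](O)C[C@H](O[Si](C)(C)C(C)(C)C)[C@@H]2[C@]13CCC[C@]2(C)C(=O)OC | intermediate
24 | cyclopropyl ketone (C8=O) | C3[C@H]1C(=O)C[C@H](O[Si](C)(C)C(C)(C)C)[C@@H]2[C@]13CCC[C@]2(C)C(=O)OC | intermediate
25 | diiodosamarium C8–C9 enolate (10β-methyl) | C1=C(O[Sm](I)I)C[C@H](O[Si](C)(C)C(C)(C)C)[C@@H]2[C@]1(C)CCC[C@]2(C)C(=O)OC | intermediate
26 | C8–C9 trimethylsilyl enol ether (10β-methyl, 6α-OTBS) | C1=C(O[Si](C)(C)C)C[C@H](O[Si](C)(C)C(C)(C)C)[C@@H]2[C@]1(C)CCC[C@]2(C)C(=O)OC | intermediate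
27 | lithium C8–C9 enolate | C1=C(O[Li])C[C@H](O[Si](C)(C)C(C)(C)C)[C@@H]2[C@]1(C)CCC[C@]2(C)C(=O)OC | intermediate
28 | 9α-[(Z)-3-iodobut-2-enyl] 8-ketone (9-epi) | I/C(C)=C\C[C@@H]1C(=O)C[C@H](O[Si](C)(C)C(C)(C)C)[C@@H]2[C@]1(C)CCC[C@]2(C)C(=O)OC | intermediate
29 | 9β-[(Z)-3-iodobut-2-enyl] 8-ketone (9α-H) | I/C(C)=C\C[C@H]1C(=O)C[C@H](O[Si](C)(C)C(C)(C)C)[C@@H]2[C@]1(C)CCC[C@]2(C)C(=O)OC | intermediate
30 | tributyl(vinyl)stannane | C=C[Sn](CCCC)(CCCC)CCCC | starting material
31 | (12Z)-dienyl 8-ketone (6α-OTBS) | C=C/C(C)=C\C[C@H]1C(=O)C[C@H](O[Si](C)(C)C(C)(C)C)[C@@H]2[C@]1(C)CCC[C@]2(C)C(=O)OC | intermediate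
32 | methyl 6α-(tert-butyldimethylsilyloxy)labda-8(17),12Z,14-trien-19-oate | C=C/C(C)=C\C[C@H]1C(=C)C[C@H](O[Si](C)(C)C(C)(C)C)[C@@H]2[C@]1(C)CCC[C@]2(C)C(=O)OC | intermediate
33 | methyl 6α-hydroxylabda-8(17),12Z,14-trien-19-oate | C=C/C(C)=C\C[C@H]1C(=C)C[C@H](O)[C@@H]2[C@]1(C)CCC[C@]2(C)C(=O)OC | intermediate
34 | methyl 6α-acetoxylabda-8(17),12Z,14-trien-19-oate (CNP0212193.2) | C=C/C(C)=C\C[C@H]1C(=C)C[C@H](OC(C)=O)[C@@H]2[C@]1(C)CCC[C@]2(C)C(=O)OC | target

Total step count: 20. Longest linear sequence: 17 (steps 1–3, then 7–20).

Steps most likely to fail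

**Step 7.** The enol ether may react on both faces because the two C4 substituents are alike in size. The free C6 carbinol may also close onto the cis ester before it is silylated. The fallback makes C4 quaternary last, so that C5 is set next to a tertiary centre and methyl enters under control of the finished C5 substituent.
- It sets out from 11 and 6. RhCl(PPh3)3-catalysed 1,4-hydrosilylation of 11 with Et3SiH should give racemic methyl 3-(triethylsilyloxy)cyclohex-2-ene-1-carboxylate F1.
- F1 is used in excess with BF3·OEt2 and 6. Only the enantiomer whose ester lies opposite to the face demanded by the aldehyde should react readily, giving the 4-demethyl aldol adduct F2, in which the ester is trans to the side chain and lactonisation is disfavoured.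
- TBSOTf and 2,6-lutidine give the 4-demethyl silyl ether F3, and Cp2TiMe2 gives the 4-demethyl methylene compound F4.
- LiN(i-Pr)2 followed by MeI alkylates the C4 ester enolate anti to the bulky C5 substituent. This places methyl α and the ester β and comes back to the route at 18.

**Step 14.** After ring opening, the C20 radical or its organosamarium successor may add to the 1,3-diaxial C19 ester carbonyl. Alternatively, the enolate may be protonated before silylation, so that the positional information is lost. The fallback opens the ring ionically instead of reductively.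
- It sets out from 24. Me3SiI (from Me3SiCl and NaI) with Et3N in CH2Cl2–MeCN at −20 °C silylates the carbonyl oxygen while iodide attacks the unhindered C20 methylene.
- This cleaves the same C9–C20 bond and gives the 20-iodo silyl enol ether F5.
- Bu3SnH with AIBN in benzene then replaces iodine by hydrogen in a radical chain and comes back to the route at 26.

**Step 15.** Proton exchange between the lithium enolate and the alkylated ketone may move the enolate to C7, which would open the way to loss of the silyloxy group and to over-alkylation. The fallback uses neutral palladium enolate chemistry with a plain allyl group and rebuilds the chain afterwards.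
- It sets out from 24. The samarium enolate 25 is generated as in step 14 but quenched with allyl chloroformate to give the allyl enol carbonate F6.
- Pd(PPh3)4 in THF triggers a decarboxylative Tsuji allylation at C9 only and gives the 9α-allyl ketone F7, which NaOMe in MeOH equilibrates to the 9β-allyl ketone F8.
- Ozonolysis with PPh3 work-up gives the keto aldehyde F9.
- A Stork–Zhao type olefination with Ph3P=C(I)CH3 (from ethyltriphenylphosphonium iodide, n-BuLi, I2 and NaN(SiMe3)2) converts only the aldehyde into the (Z)-iodoalkene and returns to the route at 29.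

Further compounds
F1 | step 7 | racemic methyl 3-(triethylsilyloxy)cyclohex-2-ene-1-carboxylate | COC(=O)C1CCCC(O[Si](CC)(CC)CC)=C1
F2 | step 7 | 4-demethyl aldol adduct (C4-H, ester trans to the C5 side chain) | C=C[C@@H](OCc1ccc(OC)cc1)C[C@H](O)[C@@H]2C(=O)CCC[C@H]2C(=O)OC
F3 | step 7 | 4-demethyl silyl ether (6-OTBS, C10 ketone) | C=C[C@@H](OCc1ccc(OC)cc1)C[C@H](O[Si](C)(C)C(C)(C)C)[C@@H]2C(=O)CCC[C@H]2C(=O)OC
F4 | step 7 | 4-demethyl methylene compound (6-OTBS, C10=CH2) | C=C[C@@H](OCc1ccc(OC)cc1)C[C@H](O[Si](C)(C)C(C)(C)C)[C@@H]2C(=C)CCC[C@H]2C(=O)OC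
F5 | step 14 | 20-iodo silyl enol ether | C1=C(O[Si](C)(C)C)C[C@H](O[Si](C)(C)C(C)(C)C)[C@@H]2[C@]1(CI)CCC[C@]2(C)C(=O)OC
F6 | step 15 | allyl enol carbonate (C8–C9) | C1=C(OC(=O)OCC=C)C[C@H](O[Si](C)(C)C(C)(C)C)[C@@H]2[C@]1(C)CCC[C@]2(C)C(=O)OC
F7 | step 15 | 9α-allyl ketone | C=CC[C@@H]1C(=O)C[C@H](O[Si](C)(C)C(C)(C)C)[C@@H]2[C@]1(C)CCC[C@]2(C)C(=O)OC
F8 | step 15 | 9β-allyl ketone | C=CC[C@H]1C(=O)C[C@H](O[Si](C)(C)C(C)(C)C)[C@@H]2[C@]1(C)CCC[C@]2(C)C(=O)OC
F9 | step 15 | keto aldehyde (C12 aldehyde, C8 ketone) | O=CC[C@H]1C(=O)C[C@H](O[Si](C)(C)C(C)(C)C)[C@@H]2[C@]1(C)CCC[C@]2(C)C(=O)OC
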